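Atom labels: C7/C7' = ArCH–O, C8/C8' = bridgehead C–OH, C9/C9' = OCH2; ring 1 = C7–O–C9'–C8'–C8, ring 2 = C7'–O–C9–C8–C8'. The two rings share only the C8–C8' bond and each adds to it just one ArCH–O–CH2 triad, so the bicycle is two carbonyl ylides laid onto a two-carbon unit, with the bridgehead hydroxyls carried as C–B bonds.
Retrosynthesis: the benzyl–O bonds are cut first, then C8–O and C8'–O (back to C–B), then C7–C8 and C9'–C8' (ring 1) together with C7'–C8' and C9–C8 (ring 2), and last the O–CH2Cl and C7–Si bonds of the ylide precursor.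
Forward: O-benzylvanillin is taken through an α-silyl carbinol and a methylthiomethyl ether to the chloromethyl ether; CsF then builds ring 1 on pinB–C≡C–Bpin and ring 2 on the resulting diboryl-dihydrofuran in one flask; oxidation, enantiomer separation and hydrogenolysis follow.
Stereochemistry: the cis ring fusion comes from suprafacial addition to the alkene, C7 and C7' relative to the bridgeheads from anti and exo approach of the second ylide, both C–O bonds from C–B oxidation with retention, and the absolute configuration from separation of the enantiomers of the dibenzyl diol on a chiral stationary phase.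

Key step: step 4

Remark: 1, 6 and PhMe2Si–Bpin are taken as purchasable. Compounds 2–5 are racemic at the silicon-bearing carbon, which is flattened in step 4. Compounds 8, 9 and 10 are racemates, named rac and drawn as the enantiomer that is carried on.

Step 1
Reactants: 1 4-(benzyloxy)-3-methoxybenzaldehyde
Product: 3 rac-[4-(benzyloxy)-3-methoxyphenyl][dimethyl(phenyl)silyl]methanol, via O-pinacolboryl ether 2 (not isolated)
Conditions: PhMe2Si–Bpin (1.2 equiv), CuCl (5 mol %), 1,3-bis(2,6-diisopropylphenyl)imidazolium chloride (5 mol %), NaOt-Bu (12 mol %), THF, rt; then aq. NH4Cl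
Reagents that add atoms: dimethyl(phenyl)silylboronic acid pinacol ester, C[Si](C)(c1ccccc1)B1OC(C)(C)C(C)(C)O1
Why: Copper-catalysed 1,2-addition of a silyl nucleophile from a silylboronate to an aldehyde, in which the copper alkoxide is O-borylated at once and so cannot undergo Brook rearrangement; the new stereocentre is racemic and is erased in step 4.

Step 2
Reactants: 3 rac-[4-(benzyloxy)-3-methoxyphenyl][dimethyl(phenyl)silyl]methanol
Product: 4 rac-{[4-(benzyloxy)-3-methoxyphenyl][(methylsulfanyl)methoxy]methyl}dimethyl(phenyl)silane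
Conditions: Me2S (8 equiv), (BzO)2 (4 equiv), MeCN, 0 °C
Reagents that add atoms: dimethyl sulfide, CSC
Why: Pummerer-type methylthiomethylation of an alcohol (the benzoyloxysulfonium salt collapses to MeS(+)=CH2, which the hindered hydroxyl captures); no alkoxide is formed, so the α-silyl carbinol is not exposed to Brook rearrangement, and no strong acid is present to ionise the electron-rich benzylic C–O bond.

Step 3
Reactants: 4 rac-{[4-(benzyloxy)-3-methoxyphenyl][(methylsulfanyl)methoxy]methyl}dimethyl(phenyl)silane
Product: 5 rac-{[4-(benzyloxy)-3-methoxyphenyl](chloromethoxy)methyl}dimethyl(phenyl)silane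
Conditions: SO2Cl2 (1.0 equiv), cyclohexene (2 equiv), CH2Cl2, −78 °C to 0 °C; volatiles removed, crude 5 used at once
Reagents that add atoms: sulfuryl chloride, ClS(Cl)(=O)=O
Why: Chlorinolysis of an O,S-acetal (S-chlorination, loss of MeSCl, chloride capture of the oxocarbenium ion), the usual non-acidic route to chloromethyl ethers of acid-labile alkoxybenzyl alcohols; cyclohexene traps MeSCl before it can attack the arene.

Step 4
Reactants: 5 rac-{[4-(benzyloxy)-3-methoxyphenyl](chloromethoxy)methyl}dimethyl(phenyl)silane (two molecules); 6 1,2-bis(4,4,5,5-tetramethyl-1,3,2-dioxaborolan-2-yl)ethyne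
Product: 9 rac-(1R,2S,5R,6S)-2,6-bis[4-(benzyloxy)-3-methoxyphenyl]-1,5-bis(4,4,5,5-tetramethyl-1,3,2-dioxaborolan-2-yl)-3,7-dioxabicyclo[3.3.0]octane, via carbonyl ylide 7 (not isolated), via 3,4-diboryl-2,5-dihydrofuran 8 (not isolated)
Conditions: CsF (flame-dried, excess), MeCN, rt, slow addition of 5 (3 equiv) to 6 and CsF; chromatography
Reagents that add atoms: none
Why: Proposed new method: fluoride attacks silicon of 5 while chloride departs from the OCH2Cl carbon, so that a 1,3-elimination releases the non-stabilised carbonyl ylide 7 (ArCH=O(+)–CH2(−)), which adds as a 4π component to the boron-activated triple bond of 6 to give dihydrofuran 8 and then, as a second molecule, to the 1,2-diborylalkene of 8, whose two vacant boron p orbitals keep the LUMO low. The closest known reactions are the CsF-induced generation of such ylides from chloromethyl α-silylalkyl ethers with trapping by electron-poor alkenes and alkynes, and the 1,3-dipolar cycloadditions of alkynyl- and alkenylboronates with nitrile oxides, diazoalkanes and azomethine ylides; pinacol boronates are known to survive fluoride-triggered silyl eliminations such as aryne generation, and CsF is barely soluble in MeCN. Ring 1 closes by an intermolecular concerted [3+2] cycloaddition across the alkyne (bonds C7–C8 and C9'–C8'), and ring 2 by a second intermolecular [3+2] cycloaddition across the C8=C8' alkene (bonds C7'–C8' and C9–C8). C7 arises as a racemate in the first addition; C8 and C8' are set together by the suprafacial second addition, which can only give the cis fusion and should take place on the alkene face remote from the C7 aryl group, and C7' is set by the exo position of the ylide aryl group, turned outward from ring 1, which places the two aryl and the two boryl groups on the convex side of the bicycle. The step needs head-to-tail regiochemistry in the second addition, which should follow on steric grounds because the aryl-bearing ylide terminus prefers C8', flanked by CH2, over C8, flanked by CH(Ar); it fixes no absolute configuration, which is left to step 6.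

Step 5
Reactants: 9 rac-(1R,2S,5R,6S)-2,6-bis[4-(benzyloxy)-3-methoxyphenyl]-1,5-bis(4,4,5,5-tetramethyl-1,3,2-dioxaborolan-2-yl)-3,7-dioxabicyclo[3.3.0]octane
Product: 10 rac-(1S,2R,5S,6R)-2,6-bis[4-(benzyloxy)-3-methoxyphenyl]-3,7-dioxabicyclo[3.3.0]octane-1,5-diol
Conditions: H2O2 (30% aq.), NaOH, THF/H2O, 0 °C to rt
Reagents that add atoms: hydrogen peroxide, OO
Why: Boronate oxidation (hydroperoxide ate complex, 1,2-shift of carbon from boron to oxygen with retention), well established for tertiary and for vicinal bis(boronates), should give the cis-diol; the rearrangement is expected to outrun β-alkoxy elimination, and the benzyl and ring ethers are inert.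

Step 6
Reactants: 10 rac-(1S,2R,5S,6R)-2,6-bis[4-(benzyloxy)-3-methoxyphenyl]-3,7-dioxabicyclo[3.3.0]octane-1,5-diol
Product: 11 (1S,2R,5S,6R)-2,6-bis[4-(benzyloxy)-3-methoxyphenyl]-3,7-dioxabicyclo[3.3.0]octane-1,5-diol
Conditions: preparative HPLC, cellulose tris(3,5-dimethylphenylcarbamate) on silica, n-hexane/i-PrOH, rt
Reagents that add atoms: none
Why: Chromatographic resolution of a racemate on a polysaccharide chiral stationary phase, the usual way to separate furofuran lignan enantiomers; no bond is made or broken, so the four stereocentres stay as set, and the enantiomer to keep is identified by the sign of rotation of the prinsepiol derived from it.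

Step 7
Reactants: 11 (1S,2R,5S,6R)-2,6-bis[4-(benzyloxy)-3-methoxyphenyl]-3,7-dioxabicyclo[3.3.0]octane-1,5-diol
Product: 12 prinsepiol
Conditions: H2 (1 atm), Pd/C (10 %), EtOAc, rt, stopped at full conversion
Reagents that add atoms: none
Why: Catalytic hydrogenolysis of aryl benzyl ethers, which in a neutral solvent are cleaved far faster than the dialkyl benzylic C–O bonds of the furofuran; no stereocentre is touched.

Compound list
1 | 4-(benzyloxy)-3-methoxybenzaldehyde (O-benzylvanillin) | COc1cc(C=O)ccc1OCc1ccccc1 | starting material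
2 | 2-{[4-(benzyloxy)-3-methoxyphenyl][dimethyl(phenyl)silyl]methoxy}-4,4,5,5-tetramethyl-1,3,2-dioxaborolane, racemic, not isolated | COc1cc(C(OB2OC(C)(C)C(C)(C)O2)[Si](C)(C)c3ccccc3)ccc1OCc4ccccc4 | intermediate
3 | rac-[4-(benzyloxy)-3-methoxyphenyl][dimethyl(phenyl)silyl]methanol | COc1cc(C(O)[Si](C)(C)c2ccccc2)ccc1OCc3ccccc3 | intermediate
4 | rac-{[4-(benzyloxy)-3-methoxyphenyl][(methylsulfanyl)methoxy]methyl}dimethyl(phenyl)silane | COc1cc(C(OCSC)[Si](C)(C)c2ccccc2)ccc1OCc3ccccc3 | intermediate
5 | rac-{[4-(benzyloxy)-3-methoxyphenyl](chloromethoxy)methyl}dimethyl(phenyl)silane | COc1cc(C(OCCl)[Si](C)(C)c2ccccc2)ccc1OCc3ccccc3 | intermediate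
6 | 1,2-bis(4,4,5,5-tetramethyl-1,3,2-dioxaborolan-2-yl)ethyne | CC1(C)OB(C#CB2OC(C)(C)C(C)(C)O2)OC1(C)C | starting material
7 | carbonyl ylide [4-(benzyloxy)-3-methoxybenzylidene]oxonium methylide, not isolated | [CH2-][O+]=Cc1ccc(OCc2ccccc2)c(OC)c1 | intermediate
8 | rac-(2S)-2-[4-(benzyloxy)-3-methoxyphenyl]-3,4-bis(4,4,5,5-tetramethyl-1,3,2-dioxaborolan-2-yl)-2,5-dihydrofuran, not isolated | COc1cc([C@H]2OCC(B3OC(C)(C)C(C)(C)O3)=C2B4OC(C)(C)C(C)(C)O4)ccc1OCc5ccccc5 | intermediate
9 | rac-(1R,2S,5R,6S)-2,6-bis[4-(benzyloxy)-3-methoxyphenyl]-1,5-bis(4,4,5,5-tetramethyl-1,3,2-dioxaborolan-2-yl)-3,7-dioxabicyclo[3.3.0]octane, aryl and boryl groups all on the convex face | COc1cc([C@H]2OC[C@]3(B4OC(C)(C)C(C)(C)O4)[C@@H](c5ccc(OCc6ccccc6)c(OC)c5)OC[C@]23B7OC(C)(C)C(C)(C)O7)ccc1OCc8ccccc8 | intermediate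
10 | rac-(1S,2R,5S,6R)-2,6-bis[4-(benzyloxy)-3-methoxyphenyl]-3,7-dioxabicyclo[3.3.0]octane-1,5-diol | COc1cc([C@H]2OC[C@]3(O)[C@@H](c4ccc(OCc5ccccc5)c(OC)c4)OC[C@]23O)ccc1OCc6ccccc6 | intermediate
11 | (1S,2R,5S,6R)-2,6-bis[4-(benzyloxy)-3-methoxyphenyl]-3,7-dioxabicyclo[3.3.0]octane-1,5-diol, single enantiomer | COc1cc([C@H]2OC[C@]3(O)[C@@H](c4ccc(OCc5ccccc5)c(OC)c4)OC[C@]23O)ccc1OCc6ccccc6 | intermediate
12 | prinsepiol, (1S,2R,5S,6R)-2,6-bis(4-hydroxy-3-methoxyphenyl)-3,7-dioxabicyclo[3.3.0]octane-1,5-diol | COc1cc([C@H]2OC[C@]3(O)[C@@H](c4ccc(O)c(OC)c4)OC[C@]23O)ccc1O | target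

Total step count: 7. Longest linear sequence: 7 steps (1 to 12; 6 is purchased).

Steps most likely to fail

Step 4. The second cycloaddition to the hindered tetrasubstituted diborylalkene may be too slow to compete with self-reaction of the ylide. It may also give head-to-head or endo-aryl adducts, and fluoride may bind to boron and cause protodeboronation or alkynyl transfer to the chloromethyl ether. The fallback is an enantioselective route of known reactions that sets out from 1 and comes back at 11, so that steps 5 and 6 are not needed. Addition of 1-bromovinyllithium (vinyl bromide, LDA, THF/Et2O/pentane, −110 °C) to 1 should give the racemic 2-bromoallylic alcohol F1. Oxidation with MnO2 gives the α-bromo enone F2. CBS reduction, with the oxazaborolidine enantiomer chosen to deliver the (R)-carbinol, gives the (R)-2-bromoallylic alcohol F3. Part of F3 is converted with Me3SnSnMe3 and Pd(PPh3)4 into the vinylstannane F4. Stille coupling of F3 with F4 (Pd(PPh3)4, CuCl, LiCl, DMSO) joins C8 to C8' and gives the C2-symmetric diene diol F5. Hydroxyl-directed epoxidation of both 1,1-disubstituted alkenes (VO(acac)2, t-BuOOH) should give the bis-epoxide F6. With mild acid (pyridinium p-toluenesulfonate) each C7 hydroxyl opens the epoxide of the other half at its CH2 terminus (5-exo), which closes rings 1 and 2 and leaves the two bridgehead hydroxyls cis, that is 11.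

Step 3. The electron-rich arene may be chlorinated or sulfenylated, and the benzylic C–O bond of the labile chloromethyl ether may ionise during its formation or concentration. The fallback sets out from 3 and comes back at 5: direct chloromethylation with paraformaldehyde and Me3SiCl in CH2Cl2 at 0 °C, through the hemiformal and exchange of its hydroxyl for chloride, with no sulfur reagent and no oxidant. It bypasses 4 and makes no new compound (F0).

Step 7. Over-reduction may occur: once the para-hydroxyl groups are free, the benzylic C7–O and C7'–O ring bonds become prone to hydrogenolysis, which would open the furofuran. The fallback sets out from 11 and comes back at 12: non-reductive debenzylation with BCl3 and pentamethylbenzene as cation scavenger in CH2Cl2 at −78 °C, followed by methanol quench to free the diol from boron. It makes no new compound (F0).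

Further compounds
F1 | step 4 | rac-1-[4-(benzyloxy)-3-methoxyphenyl]-2-bromoprop-2-en-1-ol | COc1cc(C(O)C(Br)=C)ccc1OCc1ccccc1
F2 | step 4 | 1-[4-(benzyloxy)-3-methoxyphenyl]-2-bromoprop-2-en-1-one | COc1cc(C(=O)C(Br)=C)ccc1OCc1ccccc1
F3 | step 4 | (R)-1-[4-(benzyloxy)-3-methoxyphenyl]-2-bromoprop-2-en-1-ol | COc1cc([C@@H](O)C(Br)=C)ccc1OCc2ccccc2
F4 | step 4 | (R)-1-[4-(benzyloxy)-3-methoxyphenyl]-2-(trimethylstannyl)prop-2-en-1-ol | COc1cc([C@@H](O)C(=C)[Sn](C)(C)C)ccc1OCc2ccccc2
F5 | step 4 | (1R,4R)-1,4-bis[4-(benzyloxy)-3-methoxyphenyl]-2,3-dimethylidenebutane-1,4-diol | COc1cc([C@@H](O)C(=C)C(=C)[C@H](O)c3ccc(OCc4ccccc4)c(OC)c3)ccc1OCc2ccccc2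
F6 | step 4 | (R,R)-[(2S,2'S)-2,2'-bioxirane-2,2'-diyl]bis{[4-(benzyloxy)-3-methoxyphenyl]methanol} | COc1cc([C@@H](O)[C@@]5(CO5)[C@]6(CO6)[C@H](O)c3ccc(OCc4ccccc4)c(OC)c3)ccc1OCc2ccccc2
F0 | step 3 | none | none
F0 | step 7 | none | none
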